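## Retrosynthetic overview

1. The target comes from its bis-silyl ether, which is formed by a transannular vinylogous Michael addition and reoxidation of a 20-membered naphthoquinone lactone–lactam; this last ring closure makes the azepinone and the quaternary centre.
2. The 20-membered ring comes from ring-closing metathesis of a but-3-enamide with a methacrylate ester, which creates the 2-methylglutaconate unit.
3. The naphthoquinone comes from a Diels–Alder reaction and aromatisation between a 2-amido-1,4-benzoquinone and a 1-acyl-2-siloxy-3-methylbutadiene that carries the whole ansa chain.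
4. The chain comes from γ-alkylation of a diketone dianion with a Z-allylic iodide; the Z-alkene and syn-diol come from Lindlar reduction after chelation-controlled addition of an alkynylzinc to an L-leucic acid-derived aldehyde.
5. The ethyl-bearing centre comes from Fráter–Seebach ethylation of ethyl (S)-3-hydroxybutanoate. Ring order: benzenoid ring (Diels–Alder), then 20-membered ring (metathesis), then azepinone (Michael).

Assumption: the transannular ring closure is taken to give the (R) quaternary centre as the only diastereomer, because the short ansa bridge lets the carbanion reach the quinone from one face only. All starting materials are taken as commercial.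

Abbreviations: TBS = tert-butyl(dimethyl)silyl; PMB = (4-methoxyphenyl)methyl; Tf = trifluoromethanesulfonyl.

## Route

Step 1
Reactants: 1 ethyl (3S)-3-hydroxybutanoate
Product: 2 ethyl (2S,3S)-2-ethyl-3-hydroxybutanoate
Conditions: LiN(i-Pr)2 (2.2 equiv), THF, −50 → −20 °C; then EtI, DMPU, −20 → 0 °C
Reagents that add atoms: iodoethane, CCI
Why: Fráter–Seebach alkylation, in which the chelated dilithio alkoxide–enolate is ethylated on the face away from the C3 methyl group, so the purchased centre sets the new one as the anti (2S,3S) isomer (about 95:5).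

Step 2
Reactants: 2 ethyl (2S,3S)-2-ethyl-3-hydroxybutanoate
Product: 3 (2R,3S)-2-ethylbutane-1,3-diol
Conditions: LiAlH4, Et2O, 0 °C → rt
Reagents that add atoms: none
Why: Hydride reduction of the ester to the primary alcohol, which touches no stereocentre (the descriptor changes only through priorities).

Step 3
Reactants: 3 (2R,3S)-2-ethylbutane-1,3-diol
Product: 4 (2S,3R)-3-[(TBS-oxy)methyl]pentan-2-ol
Conditions: TBSCl (1.05 equiv), imidazole, CH2Cl2, 0 °C
Reagents that add atoms: tert-butyldimethylsilyl chloride, CC(C)(C)[Si](C)(C)Cl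
Why: Silyl ether formation that is selective for the primary over the secondary hydroxyl on steric grounds.

Step 4
Reactants: 4 (2S,3R)-3-[(TBS-oxy)methyl]pentan-2-ol
Product: 5 (3R)-3-[(TBS-oxy)methyl]pentan-2-one
Conditions: Dess–Martin periodinane, CH2Cl2, 0 °C → rt
Reagents that add atoms: none
Why: Dess–Martin oxidation under non-basic conditions gives the methyl ketone without epimerising the α-centre, and the carbinol centre that served as control element is erased here.

Step 5
Reactants: 5 (3R)-3-[(TBS-oxy)methyl]pentan-2-one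
Product: 7 tert-butyl{[(2S)-2-ethylbut-3-yn-1-yl]oxy}dimethylsilane, via enol phosphate 6 (not isolated)
Conditions: LiN(i-Pr)2 (1.1 equiv), THF, −78 °C; ClP(O)(OEt)2, −78 °C → rt; then LiN(i-Pr)2 (2.3 equiv), −78 °C → rt
Reagents that add atoms: diethyl chlorophosphate, CCOP(=O)(Cl)OCC (its atoms stay only in 6)
Why: Negishi ketone-to-alkyne conversion, in which kinetic deprotonation on the methyl side, O-phosphorylation and base-induced elimination of diethyl phosphate give the terminal alkyne while the branched α-carbon is never enolised.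

Step 6
Reactants: 8 (2S)-2-hydroxy-4-methylpentanoic acid (L-leucic acid)
Product: 9 PMB (2S)-2-(PMB-oxy)-4-methylpentanoate
Conditions: NaH (2.05 equiv), PMBCl (2.2 equiv), n-Bu4NI (cat.), DMF, 0 °C → rt
Reagents that add atoms: 4-methoxybenzyl chloride, COc1ccc(CCl)cc1
Why: Double Williamson-type O-alkylation of the alkoxide and the carboxylate, with just two equivalents of base so that no ester enolate forms and the purchased centre keeps its configuration.

Step 7
Reactants: 9 PMB (2S)-2-(PMB-oxy)-4-methylpentanoate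
Product: 10 (2S)-2-(PMB-oxy)-4-methylpentanal
Conditions: i-Bu2AlH (1.1 equiv), CH2Cl2, −78 °C
Reagents that add atoms: none
Why: Partial ester reduction that stops at the aldehyde because the α-alkoxy group stabilises the tetrahedral aluminate at −78 °C.

Step 8
Reactants: 7 tert-butyl{[(2S)-2-ethylbut-3-yn-1-yl]oxy}dimethylsilane; 10 (2S)-2-(PMB-oxy)-4-methylpentanal
Product: 12 (4S,5S,8S)-8-[(TBS-oxy)methyl]-4-(PMB-oxy)-2-methyldec-6-yn-5-ol, via alkynylzinc bromide 11 (not isolated)
Conditions: 7, n-BuLi, Et2O, −78 °C; ZnBr2, −78 → 0 °C; then 10, −78 → −20 °C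
Reagents that add atoms: zinc dibromide, Br[Zn]Br (its atoms stay only in 11)
Why: Cram-chelate-controlled alkynylation, in which zinc bridges the aldehyde and PMB-ether oxygens and the acetylide attacks anti to the isobutyl group, giving the syn (5S) alcohol (about 10:1, minor isomer removed by chromatography).

Step 9
Reactants: 12 (4S,5S,8S)-8-[(TBS-oxy)methyl]-4-(PMB-oxy)-2-methyldec-6-yn-5-ol
Product: 13 (4S,5S,8S)-5-(TBS-oxy)-8-[(TBS-oxy)methyl]-4-(PMB-oxy)-2-methyldec-6-yne
Conditions: TBSOTf, 2,6-lutidine, CH2Cl2, −78 → 0 °C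
Reagents that add atoms: tert-butyldimethylsilyl trifluoromethanesulfonate, CC(C)(C)[Si](C)(C)OS(=O)(=O)C(F)(F)F
Why: Silyl ether formation with the reactive triflate protects the hindered propargylic alcohol.

Step 10
Reactants: 13 (4S,5S,8S)-5-(TBS-oxy)-8-[(TBS-oxy)methyl]-4-(PMB-oxy)-2-methyldec-6-yne
Product: 14 (4S,5S,6Z,8S)-5-(TBS-oxy)-8-[(TBS-oxy)methyl]-4-(PMB-oxy)-2-methyldec-6-ene
Conditions: H2 (1 atm), Pd/CaCO3 poisoned with Pb(OAc)2, quinoline, EtOAc, rt
Reagents that add atoms: none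
Why: Lindlar semihydrogenation delivers both hydrogens syn on the poisoned palladium surface and gives the Z-alkene only, leaving the benzylic ether intact.

Step 11
Reactants: 14 (4S,5S,6Z,8S)-5-(TBS-oxy)-8-[(TBS-oxy)methyl]-4-(PMB-oxy)-2-methyldec-6-ene
Product: 15 (2S,3Z,5S,6S)-5-(TBS-oxy)-2-ethyl-6-(PMB-oxy)-8-methylnon-3-en-1-ol
Conditions: TsOH·H2O (0.1 equiv), MeOH/CH2Cl2, 0 °C
Reagents that add atoms: none
Why: Acid-catalysed methanolysis (selective desilylation) removes the primary silyl ether much faster than the hindered secondary allylic one.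

Step 12
Reactants: 15 (2S,3Z,5S,6S)-5-(TBS-oxy)-2-ethyl-6-(PMB-oxy)-8-methylnon-3-en-1-ol
Product: 16 (4S,5S,6Z,8S)-5-(TBS-oxy)-8-(iodomethyl)-4-(PMB-oxy)-2-methyldec-6-ene
Conditions: I2, PPh3, imidazole, CH2Cl2, 0 °C → rt
Reagents that add atoms: iodine, II
Why: Appel-type iodination (Garegg–Samuelsson conditions) converts the primary alcohol to the iodide by SN2 at a non-stereogenic carbon.

Step 13
Reactants: 17 3-methylbut-3-en-2-one
Product: 18 5-methylhex-5-ene-2,4-dione
Conditions: 1-acetyl-1H-benzotriazole, MgBr2·OEt2, i-Pr2NEt, CH2Cl2, rt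
Reagents that add atoms: 1-acetyl-1H-benzotriazole, CC(=O)n1nnc2ccccc12
Why: Soft-enolisation Claisen-type C-acylation of the only enolisable position (the methyl group) gives the 1,3-diketone as its magnesium chelate.

Step 14
Reactants: 16 (4S,5S,6Z,8S)-5-(TBS-oxy)-8-(iodomethyl)-4-(PMB-oxy)-2-methyldec-6-ene; 18 5-methylhex-5-ene-2,4-dione
Product: 19 (8R,9Z,11S,12S)-11-(TBS-oxy)-8-ethyl-12-(PMB-oxy)-2,14-dimethylpentadeca-1,9-diene-3,5-dione
Conditions: 18 (1.5 equiv), LiN(i-Pr)2 (3.1 equiv), THF, 0 °C; then 16, DMPU, −78 → 0 °C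
Reagents that add atoms: none
Why: Hauser dianion γ-alkylation, in which the terminal carbanion of the diketone dianion displaces the primary iodide by SN2 and no stereocentre is touched.

Step 15
Reactants: 19 (8R,9Z,11S,12S)-11-(TBS-oxy)-8-ethyl-12-(PMB-oxy)-2,14-dimethylpentadeca-1,9-diene-3,5-dione
Product: 20 (3Z,8R,9Z,11S,12S)-3,11-bis(TBS-oxy)-8-ethyl-12-(PMB-oxy)-2,14-dimethylpentadeca-1,3,9-trien-5-one
Conditions: TBSOTf, Et3N, CH2Cl2, −78 → 0 °C
Reagents that add atoms: tert-butyldimethylsilyl trifluoromethanesulfonate, CC(C)(C)[Si](C)(C)OS(=O)(=O)C(F)(F)F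
Why: O-Silylation of the chelated Z-enol (silyl enol ether formation) gives the 2-siloxy diene; the silyl group can shuttle between the two oxygens on warming, but only this isomer is a diene and is drained in the next step.

Step 16
Reactants: 21 2,5-dimethoxyaniline; 22 but-3-enoyl chloride
Product: 23 N-(2,5-dimethoxyphenyl)but-3-enamide
Conditions: NaHCO3, EtOAc/H2O, 0 °C
Reagents that add atoms: none
Why: Schotten–Baumann N-acylation, whose biphasic bicarbonate conditions avoid isomerisation of the β,γ-unsaturated acyl group.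

Step 17
Reactants: 23 N-(2,5-dimethoxyphenyl)but-3-enamide
Product: 24 N-(3,6-dioxocyclohexa-1,4-dien-1-yl)but-3-enamide
Conditions: PhI(OCOCF3)2, MeCN/H2O, 0 °C
Reagents that add atoms: water, O
Why: Oxidative demethylation of the para-dimethoxyarene by the hypervalent iodine reagent in wet acetonitrile gives the 2-amido-1,4-benzoquinone.

Step 18
Reactants: 20 (3Z,8R,9Z,11S,12S)-3,11-bis(TBS-oxy)-8-ethyl-12-(PMB-oxy)-2,14-dimethylpentadeca-1,3,9-trien-5-one; 24 N-(3,6-dioxocyclohexa-1,4-dien-1-yl)but-3-enamide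
Product: 27 N-{5-[(4R,5Z,7S,8S)-7-(TBS-oxy)-4-ethyl-8-hydroxy-10-methylundec-5-enoyl]-6-(TBS-oxy)-7-methyl-1,4-dioxo-1,4-dihydronaphthalen-2-yl}but-3-enamide, via Diels–Alder adduct 25 (not isolated), via PMB ether 26 (not isolated)
Conditions: toluene, 70 °C; then DDQ (2.2 equiv), CH2Cl2, rt; then DDQ (1.2 equiv), CH2Cl2/H2O, rt
Reagents that add atoms: none
Why: Regioselective quinone Diels–Alder reaction in which the nucleophilic acyl-bearing diene terminus bonds to the quinone carbon β to the amide-flanked carbonyl (the other carbonyl is deactivated as a vinylogous amide), followed by DDQ dehydrogenation to the naphthoquinone and DDQ cleavage of the PMB ether, so the transient ring stereocentres are erased.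

Step 19
Reactants: 27 N-{5-[(4R,5Z,7S,8S)-7-(TBS-oxy)-4-ethyl-8-hydroxy-10-methylundec-5-enoyl]-6-(TBS-oxy)-7-methyl-1,4-dioxo-1,4-dihydronaphthalen-2-yl}but-3-enamide; 28 2-methylprop-2-enoyl chloride (methacryloyl chloride)
Product: 29 methacrylate ester of 27 at the C8 hydroxyl of the undecenoyl chain
Conditions: pyridine, DMAP (cat.), CH2Cl2, 0 °C → rt
Reagents that add atoms: none
Why: DMAP-catalysed esterification of the secondary alcohol with the acid chloride, using a weak base that leaves the amidoquinone alone.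

Step 20
Reactants: 29 methacrylate ester of 27
Product: 30 20-membered (E)-2-methylglutaconate lactone–lactam macrocycle
Conditions: second-generation Hoveyda–Grubbs catalyst [RuCl2(H2IMes)(=CH–C6H4-2-O-i-Pr)] (10 mol%), toluene (0.5 mM), 80 °C
Reagents that add atoms: none
Why: Ring-closing metathesis between the terminal alkene of the butenamide and the methacrylate at high dilution closes the 20-membered ring with loss of ethene, while the hindered internal Z-alkene does not engage.

Step 21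
Reactants: 30 20-membered (E)-2-methylglutaconate lactone–lactam macrocycle
Product: 32 bis-TBS ether of the target, via hydroquinone 31 (not isolated)
Conditions: DBU, MeCN, 0 °C → rt; then O2 (air)
Reagents that add atoms: none
Why: Transannular vinylogous Michael addition of the glutaconate dienolate through its ester α-carbon to C3 of the amidoquinone, then aerobic reoxidation; the ansa bridge allows approach from one face only, which sets the (R) quaternary centre, reversible proton transfer lets the anion reach the required geometry, and the new ring alkene is necessarily cis.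

Step 22
Reactants: 32 bis-TBS ether of the target
Product: 33 CNP0579633.1 (target)
Conditions: HF·pyridine, pyridine, THF, 0 °C → rt
Reagents that add atoms: none
Why: Fluoride-mediated cleavage of both silyl ethers (desilylation) under mildly acidic conditions that do not promote acyl migration to the freed allylic hydroxyl.

## Compound list

1 | ethyl (3S)-3-hydroxybutanoate | CCOC(=O)C[C@H](C)O | starting material
2 | ethyl (2S,3S)-2-ethyl-3-hydroxybutanoate | CCOC(=O)[C@@H](CC)[C@H](C)O | intermediate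
3 | (2R,3S)-2-ethylbutane-1,3-diol | OC[C@@H](CC)[C@H](C)O | intermediate
4 | (2S,3R)-3-({[tert-butyl(dimethyl)silyl]oxy}methyl)pentan-2-ol | CC(C)(C)[Si](C)(C)OC[C@@H](CC)[C@H](C)O | intermediate
5 | (3R)-3-({[tert-butyl(dimethyl)silyl]oxy}methyl)pentan-2-one | CC(C)(C)[Si](C)(C)OC[C@@H](CC)C(C)=O | intermediate
6 | diethyl (3R)-3-({[tert-butyl(dimethyl)silyl]oxy}methyl)pent-1-en-2-yl phosphate | CC(C)(C)[Si](C)(C)OC[C@@H](CC)C(=C)OP(=O)(OCC)OCC | intermediate
7 | tert-butyl{[(2S)-2-ethylbut-3-yn-1-yl]oxy}dimethylsilane | CC(C)(C)[Si](C)(C)OC[C@@H](CC)C#C | intermediate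
8 | (2S)-2-hydroxy-4-methylpentanoic acid (L-leucic acid) | CC(C)C[C@H](O)C(=O)O | starting material
9 | (4-methoxyphenyl)methyl (2S)-2-[(4-methoxyphenyl)methoxy]-4-methylpentanoate | CC(C)C[C@H](OCc1ccc(OC)cc1)C(=O)OCc1ccc(OC)cc1 | intermediate
10 | (2S)-2-[(4-methoxyphenyl)methoxy]-4-methylpentanal | CC(C)C[C@H](OCc1ccc(OC)cc1)C=O | intermediate
11 | bromo[(3S)-3-({[tert-butyl(dimethyl)silyl]oxy}methyl)pent-1-yn-1-yl]zinc | CC(C)(C)[Si](C)(C)OC[C@@H](CC)C#C[Zn]Br | intermediate
12 | (4S,5S,8S)-8-({[tert-butyl(dimethyl)silyl]oxy}methyl)-4-[(4-methoxyphenyl)methoxy]-2-methyldec-6-yn-5-ol | CC[C@H](CO[Si](C)(C)C(C)(C)C)C#C[C@H](O)[C@H](CC(C)C)OCc1ccc(OC)cc1 | intermediate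
13 | (4S,5S,8S)-5-(TBS-oxy)-8-[(TBS-oxy)methyl]-4-(PMB-oxy)-2-methyldec-6-yne | CC[C@H](CO[Si](C)(C)C(C)(C)C)C#C[C@H](O[Si](C)(C)C(C)(C)C)[C@H](CC(C)C)OCc1ccc(OC)cc1 | intermediate
14 | (4S,5S,6Z,8S)-5-(TBS-oxy)-8-[(TBS-oxy)methyl]-4-(PMB-oxy)-2-methyldec-6-ene | CC[C@H](CO[Si](C)(C)C(C)(C)C)/C=C\[C@H](O[Si](C)(C)C(C)(C)C)[C@H](CC(C)C)OCc1ccc(OC)cc1 | intermediate
15 | (2S,3Z,5S,6S)-5-(TBS-oxy)-2-ethyl-6-(PMB-oxy)-8-methylnon-3-en-1-ol | CC[C@H](CO)/C=C\[C@H](O[Si](C)(C)C(C)(C)C)[C@H](CC(C)C)OCc1ccc(OC)cc1 | intermediate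
16 | (4S,5S,6Z,8S)-5-(TBS-oxy)-8-(iodomethyl)-4-(PMB-oxy)-2-methyldec-6-ene | CC[C@H](CI)/C=C\[C@H](O[Si](C)(C)C(C)(C)C)[C@H](CC(C)C)OCc1ccc(OC)cc1 | intermediate
17 | 3-methylbut-3-en-2-one | CC(=O)C(C)=C | starting material
18 | 5-methylhex-5-ene-2,4-dione | CC(=O)CC(=O)C(C)=C | intermediate
19 | (8R,9Z,11S,12S)-11-(TBS-oxy)-8-ethyl-12-(PMB-oxy)-2,14-dimethylpentadeca-1,9-diene-3,5-dione | CC[C@H](CCC(=O)CC(=O)C(C)=C)/C=C\[C@H](O[Si](C)(C)C(C)(C)C)[C@H](CC(C)C)OCc1ccc(OC)cc1 | intermediate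
20 | (3Z,8R,9Z,11S,12S)-3,11-bis(TBS-oxy)-8-ethyl-12-(PMB-oxy)-2,14-dimethylpentadeca-1,3,9-trien-5-one | CC[C@H](CCC(=O)/C=C(\O[Si](C)(C)C(C)(C)C)C(C)=C)/C=C\[C@H](O[Si](C)(C)C(C)(C)C)[C@H](CC(C)C)OCc1ccc(OC)cc1 | intermediate
21 | 2,5-dimethoxyaniline | COc1ccc(OC)c(N)c1 | starting material
22 | but-3-enoyl chloride | C=CCC(Cl)=O | starting material
23 | N-(2,5-dimethoxyphenyl)but-3-enamide | COc1ccc(OC)c(NC(=O)CC=C)c1 | intermediate
24 | N-(3,6-dioxocyclohexa-1,4-dien-1-yl)but-3-enamide | C=CCC(=O)NC1=CC(=O)C=CC1=O | intermediate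
25 | N-{5-[(4R,5Z,7S,8S)-7-(TBS-oxy)-4-ethyl-8-(PMB-oxy)-10-methylundec-5-enoyl]-6-(TBS-oxy)-7-methyl-1,4-dioxo-1,4,4a,5,8,8a-hexahydronaphthalen-2-yl}but-3-enamide (cis-fused adduct, mixture at C4a, C5 and C8a) | CC[C@H](CCC(=O)C1C(O[Si](C)(C)C(C)(C)C)=C(C)CC2C1C(=O)C=C(NC(=O)CC=C)C2=O)/C=C\[C@H](O[Si](C)(C)C(C)(C)C)[C@H](CC(C)C)OCc1ccc(OC)cc1 | intermediate
26 | N-{5-[(4R,5Z,7S,8S)-7-(TBS-oxy)-4-ethyl-8-(PMB-oxy)-10-methylundec-5-enoyl]-6-(TBS-oxy)-7-methyl-1,4-dioxo-1,4-dihydronaphthalen-2-yl}but-3-enamide | CC[C@H](CCC(=O)c1c(O[Si](C)(C)C(C)(C)C)c(C)cc2c1C(=O)C=C(NC(=O)CC=C)C2=O)/C=C\[C@H](O[Si](C)(C)C(C)(C)C)[C@H](CC(C)C)OCc1ccc(OC)cc1 | intermediate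
27 | N-{5-[(4R,5Z,7S,8S)-7-(TBS-oxy)-4-ethyl-8-hydroxy-10-methylundec-5-enoyl]-6-(TBS-oxy)-7-methyl-1,4-dioxo-1,4-dihydronaphthalen-2-yl}but-3-enamide | CC[C@H](CCC(=O)c1c(O[Si](C)(C)C(C)(C)C)c(C)cc2c1C(=O)C=C(NC(=O)CC=C)C2=O)/C=C\[C@H](O[Si](C)(C)C(C)(C)C)[C@H](CC(C)C)O | intermediate
28 | 2-methylprop-2-enoyl chloride (methacryloyl chloride) | CC(=C)C(Cl)=O | starting material
29 | methacrylate of 27: (4S,5S,6Z,8R)-11-{6-(but-3-enamido)-2-(TBS-oxy)-3-methyl-5,8-dioxo-5,8-dihydronaphthalen-1-yl}-5-(TBS-oxy)-8-ethyl-2-methyl-11-oxoundec-6-en-4-yl 2-methylprop-2-enoate | CC[C@H](CCC(=O)c1c(O[Si](C)(C)C(C)(C)C)c(C)cc2c1C(=O)C=C(NC(=O)CC=C)C2=O)/C=C\[C@H](O[Si](C)(C)C(C)(C)C)[C@H](CC(C)C)OC(=O)C(C)=C | intermediate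
30 | 20-membered macrocycle: 2-amino-6-(TBS-oxy)-7-methyl-1,4-naphthoquinone bridged from N to C5 by C(=O)CH2CH=C(CH3)C(=O)O–CH(i-Bu)–CH(OTBS)–CH=CH–CH(Et)–CH2CH2C(=O); (E) enoate, (Z) ring alkene, (S) at CH(i-Bu), (S) at CH(OTBS), (R) at CH(Et) | CC[C@H]1/C=C\[C@H](O[Si](C)(C)C(C)(C)C)[C@H](CC(C)C)OC(=O)/C(C)=C/CC(=O)NC2=CC(=O)c3c(C(=O)CC1)c(O[Si](C)(C)C(C)(C)C)c(C)cc3C2=O | intermediate
31 | 1,4-dihydroxynaphthalene (hydroquinone) form of 32, azepinone already closed, (R) quaternary centre | CC[C@H]1/C=C\[C@H](O[Si](C)(C)C(C)(C)C)[C@H](CC(C)C)OC(=O)[C@]2(C)C=CC(=O)Nc3c2c(O)c2c(C(=O)CC1)c(O[Si](C)(C)C(C)(C)C)c(C)cc2c3O | intermediate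
32 | bis-TBS ether of the target (silyl groups on the phenol and on the allylic hydroxyl) | CC[C@H]1/C=C\[C@H](O[Si](C)(C)C(C)(C)C)[C@H](CC(C)C)OC(=O)[C@]2(C)C=CC(=O)NC3=C2C(=O)c2c(cc(C)c(O[Si](C)(C)C(C)(C)C)c2C(=O)CC1)C3=O | intermediate
33 | CNP0579633.1: azepinone-fused ansa naphthoquinone macrolactone with free phenol and free allylic hydroxyl | CC[C@H]1/C=C\[C@H](O)[C@H](CC(C)C)OC(=O)[C@]2(C)C=CC(=O)NC3=C2C(=O)c2c(cc(C)c(O)c2C(=O)CC1)C3=O | target

## Step count and risk

Total steps: 22. Longest linear sequence: 17 steps (steps 1–5, 8–12, 14, 15, 18–22).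

The three steps most likely to fail:

Step 18 (Diels–Alder/aromatisation). The diene is a push–pull system, so it may react slowly or with the wrong orientation. The fallback sets out from 19 and 24 and comes back at 27. It replaces the thermal cycloaddition by a stepwise polar annulation. Diketone 19 and quinone 24 are stirred with catalytic Cs2CO3 in MeCN, so that the central diketone carbon adds to the quinone carbon β to the amide-flanked carbonyl and the resulting quinone enolate closes onto the isopropenyl ketone, giving the bicyclic triketone F1. DDQ in wet CH2Cl2 aromatises it and removes the PMB group to give the naphthol alcohol F2. TBSCl and imidazole then silylate the phenol in preference to the hindered secondary alcohol and return 27.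

Step 20 (macrocyclic metathesis onto a methacrylate). The trisubstituted enoate may form too slowly and oligomers may dominate. The fallback sets out from 27 and comes back at 30. It swaps the order of alkene and ester formation. Cross-metathesis of 27 with excess methacrylic acid (same ruthenium catalyst, CH2Cl2, 40 °C) gives the (E) seco acid F3. Addition of the acid to ethoxyacetylene with catalytic [RuCl2(p-cymene)]2 gives the 1-ethoxyvinyl ester F4. Catalytic TsOH at high dilution in toluene then closes the lactone onto the chain hydroxyl. This macrolactonisation is base-free, so the glutaconate cannot attack the quinone before the ring exists.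

Step 21 (transannular Michael addition). The glutaconate anion is ambident: attack through the amide α-carbon would give a five-membered lactam instead of the azepinone. The reoxidation can also be messy. The fallback sets out from 30 and comes back at 32. It changes the bond-forming event to an addition–elimination. NBS in DMF at 0 °C brominates the enaminone-like C3 of the quinone to give the 3-bromoquinone F5. K2CO3 in MeCN then lets the ester α-carbon displace bromide. This needs no oxidant and runs with a weak heterogeneous base, and the product is 32 directly.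

## Further compounds

F1 | step 18 | N-{5-[(4R,5Z,7S,8S)-7-(TBS-oxy)-4-ethyl-8-(PMB-oxy)-10-methylundec-5-enoyl]-7-methyl-1,4,6-trioxo-1,4,4a,5,6,7,8,8a-octahydronaphthalen-2-yl}but-3-enamide (mixture at the new ring carbons) | CC[C@H](CCC(=O)C1C(=O)C(C)CC2C1C(=O)C=C(NC(=O)CC=C)C2=O)/C=C\[C@H](O[Si](C)(C)C(C)(C)C)[C@H](CC(C)C)OCc1ccc(OC)cc1
F2 | step 18 | N-{5-[(4R,5Z,7S,8S)-7-(TBS-oxy)-4-ethyl-8-hydroxy-10-methylundec-5-enoyl]-6-hydroxy-7-methyl-1,4-dioxo-1,4-dihydronaphthalen-2-yl}but-3-enamide | CC[C@H](CCC(=O)c1c(O)c(C)cc2c1C(=O)C=C(NC(=O)CC=C)C2=O)/C=C\[C@H](O[Si](C)(C)C(C)(C)C)[C@H](CC(C)C)O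
F3 | step 20 | (2E)-5-({5-[(4R,5Z,7S,8S)-7-(TBS-oxy)-4-ethyl-8-hydroxy-10-methylundec-5-enoyl]-6-(TBS-oxy)-7-methyl-1,4-dioxo-1,4-dihydronaphthalen-2-yl}amino)-2-methyl-5-oxopent-2-enoic acid | CC[C@H](CCC(=O)c1c(O[Si](C)(C)C(C)(C)C)c(C)cc2c1C(=O)C=C(NC(=O)C/C=C(\C)C(=O)O)C2=O)/C=C\[C@H](O[Si](C)(C)C(C)(C)C)[C@H](CC(C)C)O
F4 | step 20 | 1-ethoxyvinyl ester of F3 | CC[C@H](CCC(=O)c1c(O[Si](C)(C)C(C)(C)C)c(C)cc2c1C(=O)C=C(NC(=O)C/C=C(\C)C(=O)OC(=C)OCC)C2=O)/C=C\[C@H](O[Si](C)(C)C(C)(C)C)[C@H](CC(C)C)O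
F5 | step 21 | 3-bromo derivative of macrocycle 30 (bromine on the quinone carbon next to the amide-bearing carbon) | CC[C@H]1/C=C\[C@H](O[Si](C)(C)C(C)(C)C)[C@H](CC(C)C)OC(=O)/C(C)=C/CC(=O)NC2=C(Br)C(=O)c3c(C(=O)CC1)c(O[Si](C)(C)C(C)(C)C)c(C)cc3C2=O
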